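Amounts first: first end groups charged as solid must dissolve, and each dissolved one then takes a second end group and becomes either a link or a ring.

| flask | solid first end groups | second end groups | remark | time |
|---|---|---|---|---|
| red | 1 mM | 0.55 mM | run made earlier |  |
| grey | 1 mM | 0.83 mM | run made earlier |  |
| amber | 2 mM | 1.1 mM | run made earlier |  |
| flask | 1.0 mM | 1.10 mM |  | 2.5 min |

| run | time / min | links / % | first end groups / % | solid first end groups / % |
|---|---|---|---|---|
| red | 0.833 | 9 | 4 | 76 |
| red | 1.50 | 16 | 7 | 63 |
| red | 2.50 | 22 | 6 | 49 |
| red | 3.00 | 22 | 9 | 40 |
| grey | 0.417 | 7 | 5 | 83 |
| grey | 1.00 | 17 | 7 | 69 |
| grey | 2.00 | 31 | 8 | 46 |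
| grey | 3.00 | 42 | 9 | 26 |
| amber | 0.833 | 11 | 1 | 85 |
| amber | 1.50 | 17 | 2 | 79 |
| amber | 2.50 | 21 | 2 | 64 |
| amber | 3.00 | 27 | 4 | 58 |

(scatter of a reading: 1.5 percentage points)

- solid first end groups is a solid; its amount is given per volume of the solution
- steps that have been proposed: solid first end groups <-> first end groups; first end groups + second end groups -> links; first end groups + second end groups -> rings
- at the start none of the solid first end groups is in solution
- first end groups means what is dissolved; the solid is not counted in it

- amount of links at 2.5 min, in percent of the solid first end groups charged
- concentration of first end groups in solution at 80 s, in percent of saturation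
- the change that raises the amount of links at 2.5 min, in percent of the solid first end groups charged most ("none" if none brings more than 2 percentage points) (theta / epsilon / delta / none)
- amount of links at 2.5 min, in percent of the solid first end groups charged, after theta

- theta: doubling the dissolution coefficient of the solid first end groups, all else as stated
- epsilon: doubling the amount of second end groups, all else as stated
- delta: doubling the solubility of the solid first end groups, all else as stated

Rings are not read, so we take them as the charge minus links, first end groups and solid. At the last reading of each run we divide links per ring by the mean c(second end groups), which is the charge minus half of what has passed the fork. This gives 2.57 mM⁻¹ in red, 3.62 mM⁻¹ in grey and 3.41 mM⁻¹ in amber.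

Their mean, 3.20 mM⁻¹, is our fork constant g: links made per ring for each mM of second end groups present, a selectivity factor. A dissolved molecule's chance of becoming a link is g·c(second end groups) over that product plus one.

For the flask we borrow the grey run's passage through the fork, taken between its readings on either side of 2.5 min: 0.555 mM. So the chance is 72.5 %, and we reckon 40.2 % links.

The forecast says more, 44 %, with 33 % of saturation, epsilon as best change and 52 % after theta; its grounds include “Ring selectivity falls as second end groups increase”.

The flask gives 46.6 % links, epsilon as best change with a gain of 33 percentage points, and 53.6 % links after theta. In the flask, c(first end groups) stands at 59.5 % of saturation at 80 s. The forecast stands, except that its saturation figure lies 26 points below.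

    solid first end groups ⇌ first end groups, rate k1*(cs1 - [first end groups]) while solid is left; crystals form when [first end groups] > cs1 (solubility = 0.0980 mM, k = 0.117 s⁻¹)
    first end groups + second end groups → links (k = 75.1 L mol⁻¹ s⁻¹)
    first end groups + second end groups → rings, rate k3*[first end groups] as long as [second end groups] is above zero (k = 0.0234 s⁻¹)

In the flask, first end groups pass into links 2.5 times as fast as into rings at 1.09 min, but 1.4 times at 2.50 min, when c(second end groups) is 40 % of its charge and g times it gives 1.39. In the neighbour flask with 2.8 mM of second end groups, 64.5 % of that charge is left, so the mean c(second end groups) is 2.30 mM and g gives 7.36 links per ring; that flask holds 87.5 % links and 12.0 % rings.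

The data were generated by integration on assumed constants; noise was put on by code.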